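**Retrosynthesis**
1. Target 18 comes from the acetate 17 by hydrogenolysis of the two aryl benzyl ethers. 17 comes from the primary alcohol 16 by acetylation, and 16 comes from imide 15 by reductive removal of the auxiliary.
2. Key disconnection: imide 15 is assembled in one radical cascade from three pieces. An aryl radical (from ArI 4) adds to acryloyl imide 14. The resulting Lewis-acid-chelated α-imide radical adds to the CH(CH3) end of the electron-rich (E)-propenylarene 10. The benzylic radical then takes an H atom. This forms C7–Ar1 and C8–C8′ and sets C8 through the chiral auxiliary.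
3. The aryl pieces are built from catechol (guaiacyl iodide 4) and 4-chlorophenol (syringyl propenylarene 10), with benzyl protection removed at the end.
4. No ring is formed by C–C bonding. The aromatic rings come from the phenols, and the oxazolidinone is a transient auxiliary made in step 8 and removed in step 11.

**Assumption:** catechol, 4-chlorophenol, (E)-propenylboronic acid, (R)-valinol and acryloyl chloride are commercial. The Evans-type facial bias (radical attack anti to the isopropyl group) is assumed to carry over to the Lewis-acid-chelated α-imide radical, which is why the (R)-auxiliary is used to obtain 8S.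

---

**Step 1**
Reactants: 1 catechol
Product: 2 guaiacol (2-methoxyphenol)
Conditions: dimethyl carbonate (solvent), K2CO3, cat. Bu4NBr, 160 °C, sealed tube
Reagents that add atoms: dimethyl carbonate, COC(=O)OC
Why: Base-mediated methylation with dimethyl carbonate (BAl2 methyl transfer) stops largely at the monoether, because the guaiacolate anion is less reactive than the catecholate.

**Step 2**
Reactants: 2 guaiacol
Product: 3 4-iodo-2-methoxyphenol
Conditions: NIS, MeCN, rt
Reagents that add atoms: N-iodosuccinimide, O=C1CCC(=O)N1I
Why: Electrophilic aromatic iodination goes para to the strongly directing OH.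

**Step 3**
Reactants: 3 4-iodo-2-methoxyphenol
Product: 4 1-(benzyloxy)-4-iodo-2-methoxybenzene
Conditions: BnBr, K2CO3, acetone, reflux
Reagents that add atoms: benzyl bromide, BrCc1ccccc1
Why: Williamson O-benzylation masks the phenol, which would otherwise quench the radical chain.

**Step 4**
Reactants: 5 4-chlorophenol
Product: 6 2,6-dibromo-4-chlorophenol
Conditions: Br2 (2.1 equiv), CH2Cl2, 0 °C
Reagents that add atoms: bromine, BrBr
Why: The OH directs bromination to both ortho positions because the para position is blocked.

**Step 5**
Reactants: 6 2,6-dibromo-4-chlorophenol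
Product: 7 4-chloro-2,6-dimethoxyphenol
Conditions: NaOMe (5 equiv), CuI (10 mol %), MeOH/DMF, 110 °C, sealed tube
Reagents that add atoms: sodium methoxide, [Na+].[O-]C
Why: Ullmann-type Cu-catalysed methoxylation assisted by the ortho phenoxide (the classic syringaldehyde-type methoxylation), with C–Br reacting far faster than the para C–Cl, which is retained.

**Step 6**
Reactants: 7 4-chloro-2,6-dimethoxyphenol
Product: 8 2-(benzyloxy)-5-chloro-1,3-dimethoxybenzene
Conditions: BnBr, K2CO3, DMF, 60 °C
Reagents that add atoms: benzyl bromide, BrCc1ccccc1
Why: O-Benzylation; the benzyl group is removed together with the other one in the last step.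

**Step 7**
Reactants: 8 aryl chloride; 9 (E)-propenylboronic acid
Product: 10 (E)-2-(benzyloxy)-1,3-dimethoxy-5-(prop-1-en-1-yl)benzene
Conditions: Pd(OAc)2 (2 mol %), SPhos (4 mol %), K3PO4, toluene/H2O, 100 °C
Reagents that add atoms: none (the boronic acid 9 is the coupling partner)
Why: Suzuki–Miyaura coupling of an aryl chloride using a Buchwald ligand, with retention of alkene geometry to give the E-styrene.

**Step 8**
Reactants: 11 (R)-valinol
Product: 12 (R)-4-isopropyloxazolidin-2-one
Conditions: (EtO)2CO, K2CO3, 135 °C, distil off EtOH
Reagents that add atoms: diethyl carbonate, CCOC(=O)OCC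
Why: Carbonate cyclocondensation of the amino alcohol retains the stereocentre and gives the chiral auxiliary.

**Step 9**
Reactants: 12 auxiliary; 13 acryloyl chloride
Product: 14 (R)-3-acryloyl-4-isopropyloxazolidin-2-one
Conditions: n-BuLi, THF, –78 °C; then 13, –78 °C → 0 °C
Reagents that add atoms: none (acryloyl chloride 13 is the reactant)
Why: N-Acylation of the lithiated oxazolidinone gives the chelating radical acceptor.

**Step 10 (key radical step)**
Reactants: 14 acryloyl imide; 4 aryl iodide; 10 propenylarene
Product: 15 (S)-configured imide 15 (the 8S,8′R diastereomer, isolated from the mixture)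
Conditions: 14 (1.0 equiv), 4 (1.5 equiv), 10 (3 equiv), MgBr2·OEt2 (2 equiv), (Me3Si)3SiH (1.5 equiv, syringe pump over 4 h), Et3B (0.3 equiv)/air, CH2Cl2, –78 → –40 °C; silica chromatography to separate diastereomers
Reagents that add atoms: none (H comes from the silane)
Why: Proposed new method: the silyl radical abstracts I from 4 to give a nucleophilic aryl radical, which adds to the Mg-chelated acrylimide 14 (polarity matched) to give an electrophilic α-imide radical. That radical adds to the CH(CH3) terminus of the electron-rich styrene 10, giving a stabilised benzylic radical that takes H from the silane. C8 is set by attack anti to the isopropyl group of the chelated auxiliary. C8′ is set by the E-alkene in a staggered addition. Any C8′ epimer is an auxiliary-bound diastereomer and is separated by chromatography. The closest known chemistry is Lewis-acid-mediated Giese additions to N-acryloyl oxazolidinones combined with Meerwein-type aryl-alkylation of alkenes.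

**Step 11**
Reactants: 15
Product: 16 (2S,3R)-2-(4-benzyloxy-3-methoxybenzyl)-4-(4-benzyloxy-3,5-dimethoxyphenyl)-3-methylbutan-1-ol (plus recovered 12)
Conditions: LiBH4, Et2O, H2O (1 equiv), 0 °C → rt
Reagents that add atoms: none
Why: Reductive exocyclic cleavage of the N-acyl oxazolidinone gives the primary alcohol without touching the benzyl ethers; the stereocentres are not epimerised and the auxiliary is recovered.

**Step 12**
Reactants: 16
Product: 17 the primary acetate, bis-O-benzyl
Conditions: Ac2O, pyridine, cat. DMAP, CH2Cl2, rt
Reagents that add atoms: acetic anhydride, CC(=O)OC(C)=O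
Why: Standard acylation of the primary alcohol; no free phenols are present at this stage.

**Step 13**
Reactants: 17
Product: 18 target
Conditions: H2 (1 atm), 10% Pd/C, EtOAc/EtOH, rt
Reagents that add atoms: none
Why: Hydrogenolysis cleaves both aryl benzyl ethers, while the acetate, methyl ethers and stereocentres survive.

---

**Compound list**
1 | catechol | Oc1ccccc1O | starting material
2 | guaiacol | COc1ccccc1O | intermediate
3 | 4-iodo-2-methoxyphenol | COc1cc(I)ccc1O | intermediate
4 | 1-(benzyloxy)-4-iodo-2-methoxybenzene | COc1cc(I)ccc1OCc1ccccc1 | intermediate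
5 | 4-chlorophenol | Oc1ccc(Cl)cc1 | starting material
6 | 2,6-dibromo-4-chlorophenol | Oc1c(Br)cc(Cl)cc1Br | intermediate
7 | 4-chloro-2,6-dimethoxyphenol | COc1cc(Cl)cc(OC)c1O | intermediate
8 | 2-(benzyloxy)-5-chloro-1,3-dimethoxybenzene | COc1cc(Cl)cc(OC)c1OCc1ccccc1 | intermediate
9 | (E)-propenylboronic acid | C/C=C/B(O)O | starting material
10 | (E)-2-(benzyloxy)-1,3-dimethoxy-5-(prop-1-enyl)benzene | C/C=C/c1cc(OC)c(OCc2ccccc2)c(OC)c1 | intermediate
11 | (R)-valinol | CC(C)[C@@H](N)CO | starting material
12 | (R)-4-isopropyloxazolidin-2-one | CC(C)[C@@H]1COC(=O)N1 | intermediate (recovered in step 11)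
13 | acryloyl chloride | C=CC(=O)Cl | starting material
14 | (R)-3-acryloyl-4-isopropyloxazolidin-2-one | CC(C)[C@@H]1COC(=O)N1C(=O)C=C | intermediate
15 | radical adduct imide (8S,8′R) | COc1cc(C[C@H](C(=O)N3C(=O)OC[C@H]3C(C)C)[C@H](C)Cc2cc(OC)c(OCc4ccccc4)c(OC)c2)ccc1OCc1ccccc1 | intermediate
16 | bis-O-benzyl primary alcohol | COc1cc(C[C@H](CO)[C@H](C)Cc2cc(OC)c(OCc3ccccc3)c(OC)c2)ccc1OCc1ccccc1 | intermediate
17 | bis-O-benzyl acetate | COc1cc(C[C@H](COC(C)=O)[C@H](C)Cc2cc(OC)c(OCc3ccccc3)c(OC)c2)ccc1OCc1ccccc1 | intermediate
18 | target (8S,8′R) | COc1cc(C[C@H](COC(C)=O)[C@H](C)Cc2cc(OC)c(O)c(OC)c2)ccc1O | target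

**Total steps:** 13 (including the two auxiliary steps, 8 and 9).
**Longest linear sequence:** 8 steps (4 → 5 → 6 → 7 → 10 → 11 → 12 → 13).

**Three steps most likely to fail**
1. **Step 10 (three-component radical cascade).**
   - Risks: aryl radical adding to styrene 10 instead of 14; silane reducing the α-radical before it adds to the styrene; low diastereoselectivity at C8′.
   - Fallback (different approach): a photoredox radical [3+2] lactonisation of 2-bromo-3-(4-benzyloxy-3-methoxyphenyl)propanoic acid with 10. This gives the 3,4-trans-5-aryl-γ-butyrolactone, with C8 epimerisable to trans. Reductive C–O/OBn hydrogenolysis, BH3 reduction and acetylation follow. The enantiomer is then obtained by resolving the acid.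
2. **Step 5 (double Cu-catalysed methoxylation).**
   - Risks: mono-substitution, or competing loss of the para chlorine.
   - Fallback (different approach): from 4-chlorophenyl MOM ether, do sequential ortho-lithiation/borylation–H2O2 oxidation twice, then exhaustive O-methylation and MOM removal.
3. **Step 7 (Suzuki coupling of an electron-rich aryl chloride).**
   - Risks: sluggish oxidative addition and propenylboronic acid protodeboronation.
   - Fallback (different approach): Pd-catalysed formylation of 8 to the aryl aldehyde, then Wittig olefination with an ethylphosphonium ylide and I2-mediated Z→E isomerisation to give 10.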